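**Plan**

1. Locants (used for all intermediates): bicyclo[3.3.1]nonane with C1 = hydroxylated bridgehead, C2 = CH2, C3 = C–N, C4 = C–OH, C5 = bridgehead CH, C6 = C–OMe, C7/C8 = epoxide carbons (C8 on C1), C9 = ketone; ring A = C1–C5 plus C9, ring B = C5–C8 plus C1 and C9.
2. Retrosynthetic cuts, in order: the amide N–CO bond; the two epoxide C–O bonds (back to C7=C8); the C1–C8 bond (ring B opens to a ring A enol silane with an ethynyl arm on C5); the C5–C6 bond; the C1–O bond (back to a cyclohexenone).
3. Enabling feature: C1 is a quaternary, oxygen-bearing carbon α to the C9 carbonyl and bonded to C8 of a C7=C8 alkene. A C9 enol silane whose β-carbon C1 carries the oxygen can therefore add to the terminal carbon of a C6-bound alkyne, making the bridgehead and the ring B alkene together.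
4. Forward order: ring A from 1,3-cyclohexadiene (cis-diol, desymmetrisation to the C3–N/C4–O oxazolidinone, enone); then the C5 arm; then the C1 benzoate/C9 enol silane; then ring B by gold catalysis; last the amide chain and the epoxide.
5. Stereochemistry: C3/C4 from the enantioselective palladium-catalysed desymmetrisation; C5 by attack anti to the C4–O bond; C6 by the syn-selective open transition state of the acetal addition; C1 through the C5 tether in the ring closure; C7/C8 by epoxidation directed by the C1 hydroxyl.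

Key step: step 11

Assumption: the (R,R)-configured ligand (1R,2R)-N,N′-bis[2-(diphenylphosphino)benzoyl]cyclohexane-1,2-diamine is taken to give the (3aS,7aR) oxazolidinone in step 2; if the sense of induction is the reverse, the (S,S)-ligand is used and nothing else changes.

**Route**

Step 1
Reactants: 1 cyclohexa-1,3-diene
Product: 3 cis-cyclohex-2-ene-1,4-diol (meso), via endoperoxide 2 (not isolated)
Conditions: O2, tetraphenylporphyrin (cat.), visible light, CH2Cl2, 0 °C; then thiourea, MeOH (wet), rt
Reagents that add atoms: oxygen, O=O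
Why: Singlet oxygen adds to the s-cis diene in a [4+2] cycloaddition and thiourea then reduces the O–O bond of the bicyclic endoperoxide, so both hydroxyls come from one face and the diol is the meso cis isomer.

Step 2
Reactants: 3 cis-cyclohex-2-ene-1,4-diol; 4 p-toluenesulfonyl isocyanate
Product: 6 (3aS,7aR)-3-tosyl-3a,6,7,7a-tetrahydro-1,3-benzoxazol-2(3H)-one, via bis-carbamate 5 (not isolated)
Conditions: 4 (2.1 equiv), THF, rt to 50 °C; then Pd2(dba)3·CHCl3 (2.5 mol%), (R,R)-ligand (7.5 mol%), Et3N (1 equiv), THF, 0 °C to rt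
Reagents that add atoms: p-toluenesulfonyl isocyanate (4), Cc1ccc(cc1)S(=O)(=O)N=C=O
Why: Carbamoylation of both hydroxyls is followed by a palladium-catalysed asymmetric allylic substitution (desymmetrisation of a meso bis-carbamate), in which the chiral zerovalent palladium complex ionises one enantiotopic carbamate anti to the metal and the nitrogen of the other carbamate closes onto the adjacent allyl terminus from the face opposite to palladium, giving the cis-fused ring and setting C3 and C4 under ligand control.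

Step 3
Reactants: 6 N-tosyl oxazolidinone
Product: 7 (3aS,7aR)-3a,6,7,7a-tetrahydro-1,3-benzoxazol-2(3H)-one
Conditions: NaC10H8 (sodium naphthalenide, 3 equiv), DME, −78 °C; then H2O
Reagents that add atoms: none
Why: Reductive desulfonylation by single-electron transfer, in which the electron-poor N-sulfonyl carbamate accepts electrons at −78 °C far more readily than the isolated alkene or the carbamate C–O bond, so no stereocentre is touched.

Step 4
Reactants: 7 N–H oxazolidinone
Product: 8 (3aS,7aR)-3a,7a-dihydro-1,3-benzoxazole-2,6(3H,7H)-dione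
Conditions: CrO3 (15 equiv), 3,5-dimethylpyrazole (15 equiv), CH2Cl2, −20 °C
Reagents that add atoms: chromium trioxide, O=[Cr](=O)=O
Why: Allylic oxidation with the CrO3–3,5-dimethylpyrazole complex converts the only allylic methylene (C9) into the ketone, the other allylic position (C3) being a methine deactivated by the carbamate nitrogen, and the neutral, cold medium spares the β-carbamoyloxy enone that a base would aromatise.

Step 5
Reactants: 9 3-(trimethylsilyl)prop-2-ynal
Product: 10 3,3-dimethoxy-1-(trimethylsilyl)prop-1-yne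
Conditions: HC(OMe)3 (3 equiv), MeOH, p-TsOH·H2O (1 mol%), rt; NaHCO3
Reagents that add atoms: trimethyl orthoformate, COC(OC)OC; methanol, CO
Why: Acid-catalysed acetalisation of the aldehyde, driven to completion by the orthoester as water scavenger, with the alkynylsilane inert to catalytic acid.

Step 6
Reactants: 8 enone; 10 alkynyl dimethyl acetal
Product: 13 (3aS,7R,7aR)-7-[(1S)-1-methoxy-3-(trimethylsilyl)prop-2-yn-1-yl]-3a,7a-dihydro-1,3-benzoxazole-2,6(3H,7H)-dione, via bis-silyl dienol ether 11 (not isolated), via N-silyl adduct 12 (not isolated)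
Conditions: Me3SiOTf (2.3 equiv), Et3N (2.6 equiv), CH2Cl2, 0 °C; evaporate, pentane, filter under argon; then 10 (1.3 equiv), Me3SiOTf (5 mol%), CH2Cl2, −78 °C; aq. NaHCO3
Reagents that add atoms: acetal 10, COC(OC)C#C[Si](C)(C)C
Why: Soft enolisation gives the cross-conjugated 2-silyloxy diene (deprotonation at C5, not at the nitrogen-bearing C3), and a Mukaiyama-type addition of this enol silane to the alkynyl oxocarbenium ion released from the acetal forms C5–C6 and installs the C6 methoxy group directly; C5 is attacked on the convex face anti to the C4–O bond of the cis-fused carbamate, the open antiperiplanar transition state of acetal additions to cyclic enol silanes favours the required syn C5/C6 isomer, and the absence of a free enolate limits β-elimination of the carbamate oxygen.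

Step 7
Reactants: 13 β-methoxy enone
Product: 14 (3aS,4S,5S,7R,7aR)-4,5-dihydroxy-7-[(1S)-1-methoxy-3-(trimethylsilyl)prop-2-yn-1-yl]hexahydro-1,3-benzoxazole-2,6-dione
Conditions: OsO4 (5 mol%), N-methylmorpholine N-oxide (1.5 equiv), citric acid (1 equiv), t-BuOH/H2O (1:1), rt
Reagents that add atoms: N-methylmorpholine N-oxide, C[N+]1([O-])CCOCC1; water, O; osmium tetroxide (catalytic oxygen carrier), O=[Os](=O)(=O)=O
Why: Catalytic OsO4 cis-dihydroxylation of the electron-poor enone alkene, run with citric acid to speed turnover and keep the medium non-basic; the diol is expected anti to the C3 nitrogen, but the configuration at C1 and C2 is erased in the next step and is of no consequence.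

Step 8
Reactants: 14 α,β-dihydroxy ketone
Product: 16 (3aS,7R,7aR)-7-[(1S)-1-methoxy-3-(trimethylsilyl)prop-2-yn-1-yl]-2,6-dioxo-2,3,3a,6,7,7a-hexahydro-1,3-benzoxazol-5-yl benzoate, via dibenzoate 15 (not isolated)
Conditions: BzCl (2.5 equiv), pyridine, CH2Cl2, 0 °C to rt; then Et3N (3 equiv), 0 °C to rt
Reagents that add atoms: benzoyl chloride, O=C(Cl)c1ccccc1
Why: Benzoylation of both hydroxyls and then an E1cB elimination, in which the C1 hydrogen (flanked by the ketone and the benzoyloxy group) is the most acidic one, so triethylamine expels the C2 benzoate and leaves the C1 enol benzoate without passing through a free diosphenol that could tautomerise toward C5; without an acyl-transfer catalyst the carbamate N–H is not benzoylated.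

Step 9
Reactants: 16 2-benzoyloxy enone
Product: 17 (3aS,7R,7aR)-6-[(tert-butyldimethylsilyl)oxy]-7-[(1S)-1-methoxy-3-(trimethylsilyl)prop-2-yn-1-yl]-2-oxo-2,3,3a,4,7,7a-hexahydro-1,3-benzoxazol-5-yl benzoate
Conditions: t-BuMe2SiH (3 equiv), RhCl(PPh3)3 (5 mol%), toluene, 60 °C
Reagents that add atoms: tert-butyldimethylsilane, C[SiH](C)C(C)(C)C
Why: Rhodium-catalysed 1,4-hydrosilylation of the enone places hydrogen on C2 and silicon on the C9 oxygen, so the enol silane is fixed as C9=C1 with no free enolate that could shift the benzoyl group between the two oxygens, and the hindered internal alkynylsilane should react more slowly than the activated enone.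

Step 10
Reactants: 17 enol silane with silylated alkyne
Product: 18 (3aS,7R,7aR)-6-[(tert-butyldimethylsilyl)oxy]-7-[(1S)-1-methoxyprop-2-yn-1-yl]-2-oxo-2,3,3a,4,7,7a-hexahydro-1,3-benzoxazol-5-yl benzoate
Conditions: AgNO3 (10 mol%), acetone/H2O/CH2Cl2, rt, dark
Reagents that add atoms: none
Why: Silver-catalysed protodesilylation is specific for the C(sp)–SiMe3 bond (silver acetylide, then protonation), and its neutral medium should leave the O-silyl enol ether, the enol benzoate and the carbamate alone.

Step 11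
Reactants: 18 ring A enol silane with C1 benzoate, cis-oxazolidinone and propargylic methyl ether arm on C5
Product: 19 (1S,3S,4R,5R,6R)-1-benzoyloxy-6-methoxy-9-oxobicyclo[3.3.1]non-7-ene carrying the oxazolidin-2-one fused at C3–N and C4–O
Conditions: [(t-Bu)2(2-biphenylyl)P]AuNTf2 (5 mol%), acetone, H2O (2 equiv), rt
Reagents that add atoms: none
Why: The cationic monovalent gold phosphine complex binds the terminal alkyne and the enol silane carbon C1 (β to the silyloxy group on C9) adds to the terminal carbon C8 anti to gold, after which the silyloxocarbenium ion at C9 gives up silicon to water and the vinyl–gold bond at C7 is protonated, leaving the C9 ketone and the cis C7=C8 alkene. The closest known reaction is the gold-catalysed carbocyclisation of cyclic silyl enol ethers onto pendant alkynes that gives bicyclo[3.3.1]nonenones, here with a benzoyloxy group on the nucleophilic carbon. Ring B closes in the 6-endo-dig mode, both alkyne carbons ending up inside the new six-membered ring (C1, C8, C7, C6, C5, C9). The new quaternary stereocentre C1 is fixed by the C5 stereocentre: allylic strain against the C9 silyloxy group holds the arm axial on the ring A half-chair, so C8 can bond only to the face of C1 that carries the arm and the benzoate is pushed to the other face. The step needs attack at C8 and not at C7 (5-exo) and attack by C1 and not by C9; the bulky biaryl phosphine and the inductively withdrawing methoxy group on C6 disfavour positive charge at C7, and the silyl ether oxygen is a far better donor than the ester oxygen. The carbamate nitrogen lies trans to the arm across ring A and cannot reach the alkyne.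

Step 12
Reactants: 19 bicyclic keto benzoate
Product: 21 tert-butyl N-[(1S,3S,4R,5S,6R)-1,4-dihydroxy-6-methoxy-9-oxobicyclo[3.3.1]non-7-en-3-yl]carbamate, via N-Boc oxazolidinone 20 (not isolated)
Conditions: Boc2O (1.5 equiv), DMAP (0.1 equiv), Et3N, THF, rt; then MeOH, Cs2CO3 (0.3 equiv), 0 °C to rt
Reagents that add atoms: di-tert-butyl dicarbonate, CC(C)(C)OC(=O)OC(=O)OC(C)(C)C
Why: N-Acylation turns the ring carbonyl into an imide-type carbonyl, which methoxide attacks with expulsion of the Boc-amide nitrogen (the established endocyclic cleavage of N-Boc oxazolidinones by Cs2CO3 in methanol); the methyl carbonate on C4 and the tertiary α-keto benzoate on C1 are transesterified in the same pot, and the ketone cannot enolise (C1 quaternary, C5 a bridgehead), so nothing epimerises or eliminates.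

Step 13
Reactants: 21 N-Boc amino diol; 22 (E)-dodec-2-enoic acid
Product: 24 (2E)-N-[(1S,3S,4R,5S,6R)-1,4-dihydroxy-6-methoxy-9-oxobicyclo[3.3.1]non-7-en-3-yl]dodec-2-enamide, via ammonium trifluoroacetate 23 (not isolated)
Conditions: CF3CO2H/CH2Cl2 (1:4), 0 °C; evaporate; then 22 (1.1 equiv), EDC·HCl (1.2 equiv), HOBt (1.2 equiv), i-Pr2NEt (3 equiv), DMF, 0 °C to rt
Reagents that add atoms: (E)-dodec-2-enoic acid (22), CCCCCCCCC/C=C/C(=O)O
Why: Acidolysis of the tert-butyl carbamate and, after evaporation, carbodiimide amide coupling of the ammonium salt with the acid, the amine being acylated far faster than the secondary and tertiary hydroxyls and the (E)-alkene of the acid staying untouched.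

Step 14
Reactants: 24 amide with C7=C8 alkene
Product: 25 (2E)-N-[(1S,3S,4R,5S,6S,7S,8S)-7,8-epoxy-1,4-dihydroxy-6-methoxy-9-oxobicyclo[3.3.1]nonan-3-yl]dodec-2-enamide (target)
Conditions: VO(acac)2 (5 mol%), t-BuOOH (1.5 equiv, decane), CH2Cl2, 0 °C to rt
Reagents that add atoms: tert-butyl hydroperoxide, CC(C)(C)OO
Why: Hydroxyl-directed epoxidation with vanadium and tert-butyl hydroperoxide, in which the vanadate ester of the tertiary allylic C1 hydroxyl delivers oxygen to C7=C8 on its own face (also the exo face turned away from ring A) and so sets C7 and C8, while the electron-poor alkene of the enamide is not oxidised.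

**Compound list**

1 | cyclohexa-1,3-diene | C1=CC=CCC1 | starting material
2 | 2,3-dioxabicyclo[2.2.2]oct-5-ene (endoperoxide, not isolated) | C1CC2C=CC1OO2 | intermediate
3 | cis-cyclohex-2-ene-1,4-diol (meso, 1R,4S) | O[C@H]1C=C[C@@H](O)CC1 | intermediate
4 | p-toluenesulfonyl isocyanate | Cc1ccc(cc1)S(=O)(=O)N=C=O | starting material
5 | cis-cyclohex-2-ene-1,4-diyl bis(N-tosylcarbamate) (meso, not isolated) | Cc1ccc(cc1)S(=O)(=O)NC(=O)O[C@H]1C=C[C@@H](OC(=O)NS(=O)(=O)c2ccc(C)cc2)CC1 | intermediate
6 | (3aS,7aR)-3-tosyl-3a,6,7,7a-tetrahydro-1,3-benzoxazol-2(3H)-one (cis-fused) | O=C1N(S(=O)(=O)c3ccc(C)cc3)[C@H]2C=CCC[C@H]2O1 | intermediate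
7 | (3aS,7aR)-3a,6,7,7a-tetrahydro-1,3-benzoxazol-2(3H)-one | O=C1N[C@H]2C=CCC[C@H]2O1 | intermediate
8 | (3aS,7aR)-3a,7a-dihydro-1,3-benzoxazole-2,6(3H,7H)-dione | O=C1N[C@H]2C=CC(=O)C[C@H]2O1 | intermediate
9 | 3-(trimethylsilyl)prop-2-ynal | C[Si](C)(C)C#CC=O | starting material
10 | 3,3-dimethoxy-1-(trimethylsilyl)prop-1-yne | COC(OC)C#C[Si](C)(C)C | intermediate
11 | (3aS,7aR)-3-(trimethylsilyl)-6-[(trimethylsilyl)oxy]-3a,7a-dihydro-1,3-benzoxazol-2(3H)-one (not isolated) | O=C1N([Si](C)(C)C)[C@H]2C=CC(O[Si](C)(C)C)=C[C@H]2O1 | intermediate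
12 | N-trimethylsilyl derivative of 13 (not isolated) | O=C1N([Si](C)(C)C)[C@H]2C=CC(=O)[C@@H]([C@H]2O1)[C@H](OC)C#C[Si](C)(C)C | intermediate
13 | (3aS,7R,7aR)-7-[(1S)-1-methoxy-3-(trimethylsilyl)prop-2-yn-1-yl]-3a,7a-dihydro-1,3-benzoxazole-2,6(3H,7H)-dione (arm trans to the ring oxygen, syn C5/C6) | O=C1N[C@H]2C=CC(=O)[C@@H]([C@H]2O1)[C@H](OC)C#C[Si](C)(C)C | intermediate
14 | (3aS,4S,5S,7R,7aR)-4,5-dihydroxy-7-[(1S)-1-methoxy-3-(trimethylsilyl)prop-2-yn-1-yl]hexahydro-1,3-benzoxazole-2,6-dione (expected major diol, both hydroxyls anti to N) | O=C1N[C@H]2[C@H](O)[C@H](O)C(=O)[C@@H]([C@H]2O1)[C@H](OC)C#C[Si](C)(C)C | intermediate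
15 | 4,5-di-O-benzoyl derivative of 14 (same configuration, not isolated) | O=C1N[C@H]2[C@H](OC(=O)c3ccccc3)[C@H](OC(=O)c3ccccc3)C(=O)[C@@H]([C@H]2O1)[C@H](OC)C#C[Si](C)(C)C | intermediate
16 | (3aS,7R,7aR)-7-[(1S)-1-methoxy-3-(trimethylsilyl)prop-2-yn-1-yl]-2,6-dioxo-2,3,3a,6,7,7a-hexahydro-1,3-benzoxazol-5-yl benzoate | O=C1N[C@H]2C=C(OC(=O)c3ccccc3)C(=O)[C@@H]([C@H]2O1)[C@H](OC)C#C[Si](C)(C)C | intermediate
17 | (3aS,7R,7aR)-6-[(tert-butyldimethylsilyl)oxy]-7-[(1S)-1-methoxy-3-(trimethylsilyl)prop-2-yn-1-yl]-2-oxo-2,3,3a,4,7,7a-hexahydro-1,3-benzoxazol-5-yl benzoate | O=C1N[C@H]2CC(OC(=O)c3ccccc3)=C(O[Si](C)(C)C(C)(C)C)[C@@H]([C@H]2O1)[C@H](OC)C#C[Si](C)(C)C | intermediate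
18 | (3aS,7R,7aR)-6-[(tert-butyldimethylsilyl)oxy]-7-[(1S)-1-methoxyprop-2-yn-1-yl]-2-oxo-2,3,3a,4,7,7a-hexahydro-1,3-benzoxazol-5-yl benzoate | O=C1N[C@H]2CC(OC(=O)c3ccccc3)=C(O[Si](C)(C)C(C)(C)C)[C@@H]([C@H]2O1)[C@H](OC)C#C | intermediate
19 | (1S,3S,4R,5R,6R)-1-benzoyloxy-6-methoxy-9-oxobicyclo[3.3.1]non-7-ene with oxazolidin-2-one fused at C3 (N) and C4 (O), plan locants | O=C1N[C@H]2C[C@@]3(OC(=O)c4ccccc4)C(=O)[C@@H]([C@H]2O1)[C@H](OC)C=C3 | intermediate
20 | N-tert-butoxycarbonyl derivative of 19 (not isolated) | O=C1N(C(=O)OC(C)(C)C)[C@H]2C[C@@]3(OC(=O)c4ccccc4)C(=O)[C@@H]([C@H]2O1)[C@H](OC)C=C3 | intermediate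
21 | tert-butyl N-[(1S,3S,4R,5S,6R)-1,4-dihydroxy-6-methoxy-9-oxobicyclo[3.3.1]non-7-en-3-yl]carbamate | CC(C)(C)OC(=O)N[C@H]1C[C@@]2(O)C(=O)[C@@H]([C@H]1O)[C@H](OC)C=C2 | intermediate
22 | (E)-dodec-2-enoic acid | CCCCCCCCC/C=C/C(=O)O | starting material
23 | (1S,3S,4R,5S,6R)-1,4-dihydroxy-6-methoxy-9-oxobicyclo[3.3.1]non-7-en-3-aminium trifluoroacetate (not isolated) | [NH3+][C@H]1C[C@@]2(O)C(=O)[C@@H]([C@H]1O)[C@H](OC)C=C2.[O-]C(=O)C(F)(F)F | intermediate
24 | (2E)-N-[(1S,3S,4R,5S,6R)-1,4-dihydroxy-6-methoxy-9-oxobicyclo[3.3.1]non-7-en-3-yl]dodec-2-enamide | CCCCCCCCC/C=C/C(=O)N[C@H]1C[C@@]2(O)C(=O)[C@@H]([C@H]1O)[C@H](OC)C=C2 | intermediate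
25 | (2E)-N-[(1S,3S,4R,5S,6S,7S,8S)-7,8-epoxy-1,4-dihydroxy-6-methoxy-9-oxobicyclo[3.3.1]nonan-3-yl]dodec-2-enamide | CCCCCCCCC/C=C/C(=O)N[C@H]1C[C@@]2(O)C(=O)[C@@H]([C@H]1O)[C@H](OC)[C@@H]1O[C@@H]12 | target

**Totals**

Total step count: 14. Longest linear sequence: 13 steps (steps 1–4 and 6–14, from 1 to 25); step 5 is a one-step side branch.

**Steps most likely to fail**

Step 6 (C5–C6 bond). What may go wrong: ionisation of the allylic C4–O bond of the silyl dienol ether by the silyl triflate followed by loss of the C3 proton (aromatisation of ring A), or weak syn/anti discrimination with the slender alkynyl oxocarbenium ion. The fallback sets out from 8 and comes back at 13. Enone 8 is deprotonated twice with LiN(i-Pr)2 (2.2 equiv, THF, −78 °C), first at nitrogen, which makes the carbamate a poor nucleofuge, then at C5. Transmetalation with ClTi(Oi-Pr)3 and addition of aldehyde 9 at −78 °C should give, by the syn preference of cyclic titanium enolates, the β-hydroxy ketone (3aS,7R,7aR)-7-[(1S)-1-hydroxy-3-(trimethylsilyl)prop-2-yn-1-yl]-3a,7a-dihydro-1,3-benzoxazole-2,6(3H,7H)-dione F1. O-Methylation with Me3OBF4 and 1,8-bis(dimethylamino)naphthalene in CH2Cl2 then gives 13.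

Step 11 (ring closure). What may go wrong: hydrolytic loss of the silyl group from the enol ether before the carbon–carbon bond forms, hydration of the alkyne, or closure at C7 (5-exo). The fallback sets out from 18 and comes back at 19; it replaces π-acid activation by a polar aldol closure that can only give the six-membered ring. Anti-Markovnikov hydroboration of the terminal alkyne with dicyclohexylborane and buffered oxidation with NaBO3·4H2O should give the aldehyde (3aS,7R,7aR)-6-[(tert-butyldimethylsilyl)oxy]-7-[(1R)-1-methoxy-3-oxopropyl]-2-oxo-2,3,3a,4,7,7a-hexahydro-1,3-benzoxazol-5-yl benzoate F2. BF3·OEt2 in CH2Cl2 at −78 °C then triggers an intramolecular Mukaiyama aldol of C1 onto the aldehyde carbon C8, under the same tether control at C1, to give the β-hydroxy ketone (1S,3S,4R,5R,6R)-1-benzoyloxy-8-hydroxy-6-methoxy-9-oxobicyclo[3.3.1]nonane with the C3/C4-fused oxazolidinone F3. Syn-dehydration with the Burgess reagent (methyl N-(triethylammoniosulfonyl)carbamate, benzene, 50 °C) is possible only toward C7, because C1 has no hydrogen, and gives 19.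

Step 9 (conjugate hydrosilylation). What may go wrong: competing hydrosilylation of the alkynylsilane, or sluggish turnover with the hindered silane so that the reduction stays incomplete. The fallback sets out from 16 and comes back at 17. Conjugate reduction with [(Ph3P)CuH]6 in wet benzene gives the saturated α-benzoyloxy ketone (3aS,7R,7aR)-7-[(1S)-1-methoxy-3-(trimethylsilyl)prop-2-yn-1-yl]-2,6-dioxooctahydro-1,3-benzoxazol-5-yl benzoate F4 as a mixture at the benzoyloxy carbon. Soft enolisation with t-BuMe2SiOTf and Et3N (CH2Cl2, 0 °C) removes the more acidic hydrogen on the benzoyloxy-bearing carbon C1 and gives 17.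

**Further compounds**

F1 | step 6 | (3aS,7R,7aR)-7-[(1S)-1-hydroxy-3-(trimethylsilyl)prop-2-yn-1-yl]-3a,7a-dihydro-1,3-benzoxazole-2,6(3H,7H)-dione | O=C1N[C@H]2C=CC(=O)[C@@H]([C@H]2O1)[C@H](O)C#C[Si](C)(C)C
F2 | step 11 | (3aS,7R,7aR)-6-[(tert-butyldimethylsilyl)oxy]-7-[(1R)-1-methoxy-3-oxopropyl]-2-oxo-2,3,3a,4,7,7a-hexahydro-1,3-benzoxazol-5-yl benzoate | O=C1N[C@H]2CC(OC(=O)c3ccccc3)=C(O[Si](C)(C)C(C)(C)C)[C@@H]([C@H]2O1)[C@H](OC)CC=O
F3 | step 11 | (1S,3S,4R,5R,6R)-1-benzoyloxy-8-hydroxy-6-methoxy-9-oxobicyclo[3.3.1]nonane with oxazolidin-2-one fused at C3 (N) and C4 (O), C8 epimers | O=C1N[C@H]2C[C@@]3(OC(=O)c4ccccc4)C(=O)[C@@H]([C@H]2O1)[C@H](OC)CC3O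
F4 | step 9 | (3aS,7R,7aR)-7-[(1S)-1-methoxy-3-(trimethylsilyl)prop-2-yn-1-yl]-2,6-dioxooctahydro-1,3-benzoxazol-5-yl benzoate, epimers at C5 of the benzoxazole | O=C1N[C@H]2CC(OC(=O)c3ccccc3)C(=O)[C@@H]([C@H]2O1)[C@H](OC)C#C[Si](C)(C)C
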